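**Retrosynthetic overview**

- The C9 ester is disconnected by Mitsunobu inversion to a (2Z,6Z,10Z)-trienoic acid (two Z-selective Ando olefinations, starting from neryl acetate), the C8 ester by acylation, and the C14 aldehyde by PMB removal and MnO2 oxidation.
- Key disconnection: the C8–C9 bond of the ten-membered carbocycle. It is closed from an acyclic dialdehyde (saturated C8 aldehyde plus a 2-(PMB-oxymethyl) enal at C9) by a CrCl2/Et3SiCl pinacol-type cross-coupling through a γ-silyloxyallylchromium species.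
- Enabling feature: C8 and C9 are vicinal oxygen-bearing ring carbons and C9 is allylic to the C1=C10 enal bond of the ten-membered ring (array O–C8–C9(O)–C10(=C1)–C14), which is the retron of a γ-oxyallyl-metal addition to an aldehyde. The enal geometry is erased in the allylmetal, so an E/Z mixture converges on the ring-cis alkene.
- Ring order: the γ-lactone first (Evans syn-aldol of a succinate imide with a geranial-type enal sets C6 and C7; the exocyclic methylene is carried as CH2NMe2), then the ten-membered ring (key step), then release of the methylene.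

Key step: step 14

Remark: positions follow germacranolide numbering (ring C1–C10, lactone carbons C11–C13 with the ring oxygen on C6, C14 on C10, C15 on C4), and "melampolide" means this skeleton with a ring-cis C1=C10 bond, an E C4=C5 bond, H-6β and H-7α; it is assumed that the E/Z mixture at C1=C10 formed in step 2 needs no separation, so compounds 6–11 and 15–21 are drawn as the major isomer.

**Route**

Step 1
Reactants: 1 pent-4-yn-1-ol
Product: 2 pent-4-ynal
Conditions: TEMPO (0.1 equiv), PhI(OAc)2, CH2Cl2, rt; used as a solution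
Reagents that add atoms: none
Why: TEMPO/PhI(OAc)2 (oxoammonium) oxidation should stop at the volatile aldehyde and leave the terminal alkyne untouched.

Step 2
Reactants: 2 pent-4-ynal; 3 ethyl 2-(diethoxyphosphoryl)prop-2-enoate; 4 (4-methoxyphenyl)methanol
Product: 6 ethyl (2E)-2-{[(4-methoxybenzyl)oxy]methyl}hept-2-en-6-ynoate (major isomer of an E/Z mixture), via sodium phosphonate Michael adduct 5 (not isolated)
Conditions: 4, NaH, THF, 0 °C; 3, 0 °C; then 2, 0 °C → rt
Reagents that add atoms: none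
Why: Tandem oxa-Michael addition/Horner–Wadsworth–Emmons olefination: the alkoxide adds to the vinylphosphonate and the phosphonate anion so formed olefinates the aldehyde; the alkene geometry need not be controlled because step 14 erases it.

Step 3
Reactants: 6 ethyl (2E)-2-{[(4-methoxybenzyl)oxy]methyl}hept-2-en-6-ynoate
Product: 7 (2Z)-2-{[(4-methoxybenzyl)oxy]methyl}hept-2-en-6-yn-1-ol
Conditions: i-Bu2AlH (2.2 equiv), CH2Cl2, −78 °C; aq. potassium sodium tartrate
Reagents that add atoms: none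
Why: i-Bu2AlH 1,2-reduction of the enoate should give the allylic alcohol without touching the alkyne or the PMB ether.

Step 4
Reactants: 7 (2Z)-2-{[(4-methoxybenzyl)oxy]methyl}hept-2-en-6-yn-1-ol
Product: 8 tert-butyl{[(2E)-2-{[(4-methoxybenzyl)oxy]methyl}hept-2-en-6-yn-1-yl]oxy}dimethylsilane
Conditions: TBSCl, imidazole, CH2Cl2, 0 °C → rt
Reagents that add atoms: tert-butyl(chloro)dimethylsilane, CC(C)(C)[Si](C)(C)Cl
Why: Standard silyl ether protection of the primary allylic alcohol.

Step 5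
Reactants: 8 tert-butyl{[(2E)-2-{[(4-methoxybenzyl)oxy]methyl}hept-2-en-6-yn-1-yl]oxy}dimethylsilane
Product: 10 (2E,6E)-8-[(tert-butyldimethylsilyl)oxy]-7-{[(4-methoxybenzyl)oxy]methyl}-3-methylocta-2,6-dien-1-ol, via alkenyldimethylalane 9 (not isolated)
Conditions: Me3Al (3 equiv), Cp2ZrCl2 (0.25 equiv), CH2Cl2, 0 °C → rt; then (CH2O)n, THF, 0 °C → rt; aq. potassium sodium tartrate
Reagents that add atoms: trimethylaluminium, C[Al](C)C; paraformaldehyde (as formaldehyde), C=O
Why: Zirconium-catalysed carboalumination (Negishi) adds CH3 and Al syn across the terminal alkyne with CH3 on the internal carbon, and trapping of the alkenylalane by formaldehyde with retention should fix the E geometry of C4=C5 and install C6 as the allylic alcohol.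

Step 6
Reactants: 10 (2E,6E)-8-[(tert-butyldimethylsilyl)oxy]-7-{[(4-methoxybenzyl)oxy]methyl}-3-methylocta-2,6-dien-1-ol
Product: 11 (2E,6E)-8-[(tert-butyldimethylsilyl)oxy]-7-{[(4-methoxybenzyl)oxy]methyl}-3-methylocta-2,6-dienal
Conditions: MnO2 (15 equiv), CH2Cl2, rt
Reagents that add atoms: none
Why: MnO2 oxidation is selective for the allylic alcohol and should give the E enal without isomerisation.

Step 7
Reactants: 12 (4S)-4-benzyl-1,3-oxazolidin-2-one; 13 methyl 4-chloro-4-oxobutanoate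
Product: 14 methyl 4-[(4S)-4-benzyl-2-oxo-1,3-oxazolidin-3-yl]-4-oxobutanoate
Conditions: n-BuLi, THF, −78 °C; then 13, −78 → 0 °C
Reagents that add atoms: none
Why: N-Acylation of the lithiated oxazolidinone by the acid chloride.

Step 8
Reactants: 14 methyl 4-[(4S)-4-benzyl-2-oxo-1,3-oxazolidin-3-yl]-4-oxobutanoate; 11 (2E,6E)-8-[(tert-butyldimethylsilyl)oxy]-7-{[(4-methoxybenzyl)oxy]methyl}-3-methylocta-2,6-dienal
Product: 16 (4S)-4-benzyl-3-{[(2R,3S)-2-[(1E,5E)-7-(TBS-oxy)-6-(PMB-oxymethyl)-2-methylhepta-1,5-dien-1-yl]-5-oxooxolan-3-yl]carbonyl}-1,3-oxazolidin-2-one (trans lactone), via syn-aldol hydroxy ester 15 (not isolated)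
Conditions: Bu2BOTf, i-Pr2NEt, CH2Cl2, −78 → 0 °C; 11, −78 → 0 °C; pH 7 buffer, MeOH, H2O2; then PPTS (cat.), CH2Cl2, rt
Reagents that add atoms: none
Why: Evans syn-aldol reaction: the Z boron enolate adds through a Zimmerman–Traxler chair on the enolate face left open by the benzyl group, which sets C7 (S) and C6 (R), and the γ-hydroxy ester then closes to the trans-β,γ-disubstituted lactone.

Step 9
Reactants: 16 trans lactone imide
Product: 17 (4R,5R)-4-(hydroxymethyl)-5-[(1E,5E)-7-(TBS-oxy)-6-(PMB-oxymethyl)-2-methylhepta-1,5-dien-1-yl]oxolan-2-one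
Conditions: NaBH4 (4 equiv), THF/H2O (4:1), 0 °C → rt
Reagents that add atoms: none
Why: Borohydride reduction of the activated imide carbonyl, which is more electrophilic than the lactone, should free C8 as the primary alcohol and release the auxiliary.

Step 10
Reactants: 17 (4R,5R)-4-(hydroxymethyl) lactone
Product: 18 (4R,5R)-4-{[(tert-butyldimethylsilyl)oxy]methyl}-5-[(1E,5E)-7-(TBS-oxy)-6-(PMB-oxymethyl)-2-methylhepta-1,5-dien-1-yl]oxolan-2-one
Conditions: TBSCl, imidazole, DMF, 0 °C → rt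
Reagents that add atoms: tert-butyl(chloro)dimethylsilane, CC(C)(C)[Si](C)(C)Cl
Why: Silyl ether protection of C8–OH so that the lactone can be enolised.

Step 11
Reactants: 18 bis-TBS lactone
Product: 19 (3R,4R,5R)-3-[(dimethylamino)methyl]-4-{[(tert-butyldimethylsilyl)oxy]methyl}-5-[(1E,5E)-7-(TBS-oxy)-6-(PMB-oxymethyl)-2-methylhepta-1,5-dien-1-yl]oxolan-2-one (all-trans)
Conditions: LiN(SiMe3)2 (1.15 equiv), THF, −78 °C; CH2=NMe2+ I− (2 equiv), −78 → 0 °C
Reagents that add atoms: N,N-dimethylmethyleneiminium iodide (Eschenmoser's salt), C=[N+](C)C.[I-]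
Why: Mannich aminomethylation of the lactone lithium enolate by the iminium salt, anti to the C7 substituent; the new C11 centre (trans) is destroyed again in step 15.

Step 12
Reactants: 19 Mannich base
Product: 20 (3R,4R,5R)-3-[(dimethylamino)methyl]-4-(hydroxymethyl)-5-[(1E,5Z)-7-hydroxy-6-(PMB-oxymethyl)-2-methylhepta-1,5-dien-1-yl]oxolan-2-one
Conditions: HF·pyridine, pyridine, THF, 0 °C → rt; aq. NaHCO3
Reagents that add atoms: none
Why: HF·pyridine desilylation removes both primary TBS ethers while the PMB ether stays, and the acidic medium keeps the free C8–OH from translactonising.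

Step 13
Reactants: 20 amino diol
Product: 21 (2R,3S,4R)-4-[(dimethylamino)methyl]-2-[(1E,5E)-6-formyl-7-(PMB-oxy)-2-methylhepta-1,5-dien-1-yl]-5-oxooxolane-3-carbaldehyde
Conditions: Dess–Martin periodinane (3 equiv), NaHCO3, CH2Cl2, 0 °C → rt; used directly
Reagents that add atoms: none
Why: Dess–Martin oxidation converts the primary and the allylic alcohol into the two aldehydes under near-neutral conditions; C7 already has the thermodynamically preferred trans configuration, so no epimer should build up.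

Step 14
Reactants: 21 dialdehyde
Product: 23 (8S,9R)-13-(dimethylamino)-8β-hydroxy-14-[(4-methoxybenzyl)oxy]-9β-[(triethylsilyl)oxy]-11,13-dihydromelampolide (CH2NMe2 trans to C8 on the lactone), via γ-silyloxyallylchromium species 22 (not isolated)
Conditions: CrCl2 (8 equiv), Et3SiCl (2.5 equiv), DMF/THF (1:1), 0.003 M, syringe-pump addition of 21 over 12 h, 25 °C; aq. NaHCO3
Reagents that add atoms: chlorotriethylsilane, CC[Si](Cl)(CC)CC
Why: Proposed new method: CrCl2 reduces the Et3SiCl-activated enal of 21 (not the saturated C8 aldehyde) in two one-electron steps to the γ-silyloxyallyl species 22 with trivalent chromium on C1, which binds the C8 aldehyde oxygen and delivers C9 to C8 through a closed six-membered transition state with allyl transposition, so that the alkene reappears at C1=C10 and O9 leaves the step silylated while O8 is a chromium alkoxide (free OH after work-up). The closest known reaction type is the CrCl2/R3SiCl pinacol-type cross-coupling of enals with aldehydes through γ-siloxyallylchromium reagents, known between two molecules and for five- to seven-membered rings closed through the α-substituent of an acrolein, but not for a medium ring closed through the β-carbon. The ten-membered ring closes 10-exo-trig at the aldehyde with the allyl unit reacting in the endocyclic SE2′ mode (C9, C10 and C1 all become ring atoms), under high dilution. The step is stereoconvergent: allylchromium species equilibrate by 1,3-metal shifts faster than they add, so both enal isomers of 21 and both C1 epimers of 22 should drain through one transition state (Curtin–Hammett), in which the tether can only span C1 and C8 if C2 sits on the inside of the allyl unit, which gives the ring-cis (melampolide) C1=C10 bond. C8 is controlled by C7 (Felkin–Anh: C9 approaches anti to the C7–C11 bond with only H7 next to its path, the tether carbon C6 lying on the oxygen side), which should give 8S, and C9 by the enol-ether geometry: with C2 inside, OSiEt3 takes the outside position to avoid 1,3-allylic strain, which in the closed transition state gives the 8,9-erythro (9R) product, the usual anti sense of γ-oxyallylchromium additions; C9 is inverted in step 33. The step needs chemoselective reduction of the enal over the aldehyde (secured by conjugation), ring closure over oligomerisation (secured by dilution) and a C7–H that is not doubly activated (secured by carrying the exocyclic methylene as CH2NMe2).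

Step 15
Reactants: 23 amino macrocycle
Product: 25 (8S,9R)-8β-hydroxy-14-[(4-methoxybenzyl)oxy]-9β-[(triethylsilyl)oxy]melampolide, via trimethylammonium iodide 24 (not isolated)
Conditions: MeI (10 equiv), THF, rt; then sat. aq. NaHCO3, EtOAc, rt
Reagents that add atoms: none
Why: Exhaustive N-methylation followed by E1cB (Hofmann-type) elimination of trimethylamine is the standard release of an α-methylene lactone and needs only bicarbonate.

Step 16
Reactants: 26 ethyl 2-(hydroxymethyl)prop-2-enoate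
Product: 27 ethyl 2-{[(tert-butyldiphenylsilyl)oxy]methyl}prop-2-enoate
Conditions: TBDPSCl, imidazole, CH2Cl2, 0 °C → rt
Reagents that add atoms: tert-butyl(chloro)diphenylsilane, CC(C)(C)[Si](Cl)(c1ccccc1)c1ccccc1
Why: Silyl ether protection of the primary alcohol with a group that outlasts the later removal of the triethylsilyl ether.

Step 17
Reactants: 27 ethyl 2-{[(tert-butyldiphenylsilyl)oxy]methyl}prop-2-enoate
Product: 28 2-{[(tert-butyldiphenylsilyl)oxy]methyl}prop-2-enoic acid
Conditions: LiOH·H2O, THF/H2O, 0 °C; then 1 M HCl to pH 3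
Reagents that add atoms: lithium hydroxide, [Li+].[OH-]
Why: Saponification of the ethyl ester at 0 °C; the bulky silyloxymethyl group should slow conjugate addition of hydroxide.

Step 18
Reactants: 25 (8S,9R)-8β-hydroxy-14-(PMB-oxy)-9β-(triethylsilyloxy)melampolide; 28 2-{[(tert-butyldiphenylsilyl)oxy]methyl}prop-2-enoic acid
Product: 29 (8S,9R)-8β-[(2-{[(tert-butyldiphenylsilyl)oxy]methyl}prop-2-enoyl)oxy]-14-[(4-methoxybenzyl)oxy]-9β-[(triethylsilyl)oxy]melampolide
Conditions: 2-methyl-6-nitrobenzoic anhydride, Et3N, DMAP, CH2Cl2, rt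
Reagents that add atoms: none
Why: Shiina esterification (mixed-anhydride activation, DMAP acyl transfer) acylates the only free hydroxyl, C8–OH, with retention.

Step 19
Reactants: 29 C8 ester with 9β-OSiEt3
Product: 30 (8S,9R)-8β-[(2-{[(tert-butyldiphenylsilyl)oxy]methyl}prop-2-enoyl)oxy]-9β-hydroxy-14-[(4-methoxybenzyl)oxy]melampolide
Conditions: HF·pyridine, pyridine, THF, 0 °C
Reagents that add atoms: none
Why: Buffered HF·pyridine should cleave the secondary triethylsilyl ether much faster than the primary TBDPS ether, and the acidic medium suppresses acyl migration to O9.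

Step 20
Reactants: 31 neryl acetate [(2Z)-3,7-dimethylocta-2,6-dien-1-yl acetate]
Product: 32 (2Z)-5-(3,3-dimethyloxiran-2-yl)-3-methylpent-2-en-1-yl acetate (racemic epoxide)
Conditions: mCPBA (1.0 equiv), NaHCO3, CH2Cl2, 0 °C
Reagents that add atoms: 3-chloroperoxybenzoic acid, O=C(OO)c1cccc(Cl)c1
Why: Prilezhaev epoxidation: the peracid should attack the electron-rich distal trisubstituted alkene in preference to the one deactivated by the allylic acetate.

Step 21
Reactants: 32 epoxy acetate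
Product: 33 (2Z)-3-methyl-6-oxohex-2-en-1-yl acetate
Conditions: H5IO6, THF/H2O, 0 °C
Reagents that add atoms: none
Why: Periodic acid opens the epoxide to the diol and cleaves it (glycol cleavage) to the aldehyde and acetone without touching the Z alkene.

Step 22
Reactants: 34 ethyl 2-[bis(2-methylphenoxy)phosphoryl]acetate; 35 3-bromo-1,1-dimethoxypropane
Product: 36 ethyl 2-[bis(2-methylphenoxy)phosphoryl]-5,5-dimethoxypentanoate
Conditions: NaH, DMSO, rt; 35, NaI (0.1 equiv), 50 °C
Reagents that add atoms: none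
Why: C-Alkylation of the sodium salt of the diaryl phosphonoacetate by the primary bromide (Finkelstein assistance) gives the α-substituted Ando reagent.

Step 23
Reactants: 33 (2Z)-3-methyl-6-oxohex-2-en-1-yl acetate; 36 ethyl 2-[bis(2-methylphenoxy)phosphoryl]-5,5-dimethoxypentanoate
Product: 37 ethyl (2Z,6Z)-8-acetoxy-2-(3,3-dimethoxypropyl)-6-methylocta-2,6-dienoate
Conditions: NaH, THF, −78 °C; then 33, −78 → 0 °C
Reagents that add atoms: none
Why: Ando-type Horner–Wadsworth–Emmons olefination: the diaryl phosphonate eliminates from the kinetically formed adduct faster than it equilibrates, which should place the ester cis to the chain (Z).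

Step 24
Reactants: 37 Z-enoate acetal
Product: 38 (2Z,6Z)-2-(3,3-dimethoxypropyl)-6-methylocta-2,6-diene-1,8-diol
Conditions: i-Bu2AlH (5 equiv), CH2Cl2, −78 → −20 °C; aq. potassium sodium tartrate
Reagents that add atoms: none
Why: i-Bu2AlH reduces the enoate to the allylic alcohol and cleaves the acetate in the same operation, the acetal being inert.

Step 25
Reactants: 38 diol acetal
Product: 39 (2Z,6Z)-2-(3,3-dimethoxypropyl)-6-methylocta-2,6-diene-1,8-diyl diacetate
Conditions: Ac2O, pyridine, DMAP (0.05 equiv), CH2Cl2, 0 °C → rt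
Reagents that add atoms: acetic anhydride, CC(=O)OC(C)=O
Why: Acetylation (DMAP-catalysed acyl transfer) of both primary allylic alcohols.

Step 26
Reactants: 39 diacetate acetal
Product: 40 (2Z,6Z)-6-methyl-2-(3-oxopropyl)octa-2,6-diene-1,8-diyl diacetate
Conditions: PPTS (0.2 equiv), acetone/H2O (9:1), 45 °C
Reagents that add atoms: water, O
Why: Mild acid-catalysed acetal hydrolysis frees the aldehyde; the allylic acetates and the Z alkenes should survive.

Step 27
Reactants: 41 but-3-yn-1-ol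
Product: 42 4-methyl-3-methylidenepentan-1-ol
Conditions: i-PrMgCl (3 equiv), CuI (0.1 equiv), THF, −10 °C → rt; then 1 M HCl, 0 °C
Reagents that add atoms: isopropylmagnesium chloride, CC(C)[Mg]Cl
Why: Copper-catalysed carbomagnesiation of the homopropargylic magnesium alkoxide adds the isopropyl group to the internal alkyne carbon through the chelated alkenylmagnesium, giving the 1,1-disubstituted alkene on protonation.

Step 28
Reactants: 42 4-methyl-3-methylidenepentan-1-ol
Product: 43 5-iodo-2-methyl-3-methylidenepentane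
Conditions: I2, PPh3, imidazole, CH2Cl2, 0 °C
Reagents that add atoms: iodine, II
Why: Appel-type iodination of the primary alcohol by SN2 displacement of the oxyphosphonium group.

Step 29
Reactants: 34 ethyl 2-[bis(2-methylphenoxy)phosphoryl]acetate; 43 5-iodo-2-methyl-3-methylidenepentane
Product: 44 ethyl 2-[bis(2-methylphenoxy)phosphoryl]-6-methyl-5-methylideneheptanoate
Conditions: NaH, DMSO, rt; 43, rt
Reagents that add atoms: none
Why: C-Alkylation of the phosphonoacetate sodium salt by the primary iodide gives the second α-substituted Ando reagent.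

Step 30
Reactants: 40 (2Z,6Z)-6-methyl-2-(3-oxopropyl)octa-2,6-diene-1,8-diyl diacetate; 44 ethyl 2-[bis(2-methylphenoxy)phosphoryl]-6-methyl-5-methylideneheptanoate
Product: 45 ethyl (2Z,6Z,10Z)-12-acetoxy-6-(acetoxymethyl)-10-methyl-2-(4-methyl-3-methylidenepentyl)dodeca-2,6,10-trienoate
Conditions: NaH, THF, −78 °C; then 40, −78 → 0 °C
Reagents that add atoms: none
Why: Second Ando-type Z-selective Horner–Wadsworth–Emmons olefination, which should place the ester cis to C4 (2Z); the acetates tolerate the phosphonate anion at low temperature.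

Step 31
Reactants: 45 triene ethyl ester
Product: 46 (2Z,6Z,10Z)-12-hydroxy-6-(hydroxymethyl)-10-methyl-2-(4-methyl-3-methylidenepentyl)dodeca-2,6,10-trienoic acid
Conditions: LiOH·H2O (6 equiv), THF/MeOH/H2O, rt → 40 °C; then 1 M HCl to pH 3
Reagents that add atoms: lithium hydroxide, [Li+].[OH-]
Why: Saponification cleaves the two acetates and the hindered ethyl enoate; a Z trisubstituted enoate of this angelate type should survive lithium hydroxide at or below 40 °C without isomerisation.

Step 32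
Reactants: 46 dihydroxy acid
Product: 48 (2Z,6Z,10Z)-12-acetoxy-6-(acetoxymethyl)-10-methyl-2-(4-methyl-3-methylidenepentyl)dodeca-2,6,10-trienoic acid, via mixed acetic anhydride 47 (not isolated)
Conditions: Ac2O, pyridine, 0 °C → rt; then H2O, THF, rt
Reagents that add atoms: acetic anhydride, CC(=O)OC(C)=O
Why: Acetylation of both primary alcohols; the carboxyl group is acetylated reversibly to the mixed anhydride, which water hydrolyses at the acetyl carbonyl back to the free acid.

Step 33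
Reactants: 30 (8S,9R)-9β-hydroxy C8 ester; 48 diacetoxy trienoic acid
Product: 49 (8S,9S)-9α-{[(2Z,6Z,10Z)-12-acetoxy-6-(acetoxymethyl)-10-methyl-2-(4-methyl-3-methylidenepentyl)dodeca-2,6,10-trienoyl]oxy}-8β-[(2-{[(tert-butyldiphenylsilyl)oxy]methyl}prop-2-enoyl)oxy]-14-[(4-methoxybenzyl)oxy]melampolide
Conditions: PPh3, DIAD, toluene, 0 °C → rt
Reagents that add atoms: none
Why: Mitsunobu esterification: the carboxylate displaces the oxyphosphonium group at C9 by SN2 with inversion (9R → 9S), the cis C8 ester cannot participate from the rear side, and because the acid is never activated its Z enoate cannot isomerise.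

Step 34
Reactants: 49 diester PMB ether
Product: 50 (8S,9S)-14-hydroxy analogue of 49 (C14 primary allylic alcohol)
Conditions: DDQ (1.3 equiv), CH2Cl2/pH 7 buffer, 0 °C
Reagents that add atoms: none
Why: Oxidative cleavage of the allylic PMB ether by DDQ (hydride abstraction, then hydrolysis of the oxocarbenium ion) leaves the silyl ether, the esters and the alkenes untouched.

Step 35
Reactants: 50 C14 alcohol
Product: 51 (8S,9S)-14-oxo analogue of 50 (C10 formyl, TBDPS ether still in place)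
Conditions: MnO2 (20 equiv), CH2Cl2, rt
Reagents that add atoms: none
Why: MnO2 oxidation of the allylic alcohol gives the enal, whose formyl group is trans to C2 as formed in step 14, which is also the thermodynamically preferred geometry.

Step 36
Reactants: 51 silyl-protected aldehyde
Product: 52 CNP0240680.3
Conditions: HF·pyridine, pyridine, THF, 0 °C → rt
Reagents that add atoms: none
Why: Fluoride-mediated cleavage of the primary TBDPS ether under buffered acidic conditions should leave the acetates, the enal and both Michael acceptors untouched.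

**Compound list**

1 | pent-4-yn-1-ol | C#CCCCO | starting material
2 | pent-4-ynal | C#CCCC=O | intermediate
3 | ethyl 2-(diethoxyphosphoryl)prop-2-enoate | C=C(C(=O)OCC)P(=O)(OCC)OCC | starting material
4 | (4-methoxyphenyl)methanol | COc1ccc(CO)cc1 | starting material
5 | sodium salt of ethyl 2-(diethoxyphosphoryl)-3-[(4-methoxybenzyl)oxy]propanoate | CCOC(=O)[C-](COCc1ccc(OC)cc1)P(=O)(OCC)OCC.[Na+] | intermediate
6 | ethyl (2E)-2-{[(4-methoxybenzyl)oxy]methyl}hept-2-en-6-ynoate | C#CCC/C=C(/C(=O)OCC)COCc1ccc(OC)cc1 | intermediate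
7 | (2Z)-2-{[(4-methoxybenzyl)oxy]methyl}hept-2-en-6-yn-1-ol | C#CCC/C=C(/CO)COCc1ccc(OC)cc1 | intermediate
8 | tert-butyl{[(2E)-2-{[(4-methoxybenzyl)oxy]methyl}hept-2-en-6-yn-1-yl]oxy}dimethylsilane | C#CCC/C=C(/CO[Si](C)(C)C(C)(C)C)COCc1ccc(OC)cc1 | intermediate
9 | [(1E,5E)-7-(TBS-oxy)-6-(PMB-oxymethyl)-2-methylhepta-1,5-dien-1-yl]dimethylalane | C[Al](C)/C=C(\C)CC/C=C(/CO[Si](C)(C)C(C)(C)C)COCc1ccc(OC)cc1 | intermediate
10 | (2E,6E)-8-[(tert-butyldimethylsilyl)oxy]-7-{[(4-methoxybenzyl)oxy]methyl}-3-methylocta-2,6-dien-1-ol | OC/C=C(\C)CC/C=C(/CO[Si](C)(C)C(C)(C)C)COCc1ccc(OC)cc1 | intermediate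
11 | (2E,6E)-8-[(tert-butyldimethylsilyl)oxy]-7-{[(4-methoxybenzyl)oxy]methyl}-3-methylocta-2,6-dienal | O=C/C=C(\C)CC/C=C(/CO[Si](C)(C)C(C)(C)C)COCc1ccc(OC)cc1 | intermediate
12 | (4S)-4-benzyl-1,3-oxazolidin-2-one | O=C1OC[C@H](Cc2ccccc2)N1 | starting material
13 | methyl 4-chloro-4-oxobutanoate | COC(=O)CCC(Cl)=O | starting material
14 | methyl 4-[(4S)-4-benzyl-2-oxo-1,3-oxazolidin-3-yl]-4-oxobutanoate | COC(=O)CCC(=O)N1C(=O)OC[C@@H]1Cc1ccccc1 | intermediate
15 | methyl (3S,4R,5E,9E)-3-{[(4S)-4-benzyl-2-oxo-1,3-oxazolidin-3-yl]carbonyl}-11-(TBS-oxy)-4-hydroxy-10-(PMB-oxymethyl)-6-methylundeca-5,9-dienoate | O=C(N1C(=O)OC[C@@H]1Cc1ccccc1)[C@H]([C@H](O)/C=C(\C)CC/C=C(/CO[Si](C)(C)C(C)(C)C)COCc1ccc(OC)cc1)CC(=O)OC | intermediate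
16 | (4S)-4-benzyl-3-{[(2R,3S)-2-[(1E,5E)-7-(TBS-oxy)-6-(PMB-oxymethyl)-2-methylhepta-1,5-dien-1-yl]-5-oxooxolan-3-yl]carbonyl}-1,3-oxazolidin-2-one | O=C([C@H]1CC(=O)O[C@@H]1/C=C(\C)CC/C=C(/CO[Si](C)(C)C(C)(C)C)COCc1ccc(OC)cc1)N1C(=O)OC[C@@H]1Cc1ccccc1 | intermediate
17 | (4R,5R)-4-(hydroxymethyl)-5-[(1E,5E)-7-(TBS-oxy)-6-(PMB-oxymethyl)-2-methylhepta-1,5-dien-1-yl]oxolan-2-one | OC[C@H]1CC(=O)O[C@@H]1/C=C(\C)CC/C=C(/CO[Si](C)(C)C(C)(C)C)COCc1ccc(OC)cc1 | intermediate
18 | (4R,5R)-4-{[(tert-butyldimethylsilyl)oxy]methyl}-5-[(1E,5E)-7-(TBS-oxy)-6-(PMB-oxymethyl)-2-methylhepta-1,5-dien-1-yl]oxolan-2-one | CC(C)(C)[Si](C)(C)OC[C@H]1CC(=O)O[C@@H]1/C=C(\C)CC/C=C(/CO[Si](C)(C)C(C)(C)C)COCc1ccc(OC)cc1 | intermediate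
19 | (3R,4R,5R)-3-[(dimethylamino)methyl]-4-{[(tert-butyldimethylsilyl)oxy]methyl}-5-[(1E,5E)-7-(TBS-oxy)-6-(PMB-oxymethyl)-2-methylhepta-1,5-dien-1-yl]oxolan-2-one | CC(C)(C)[Si](C)(C)OC[C@H]1[C@H](CN(C)C)C(=O)O[C@@H]1/C=C(\C)CC/C=C(/CO[Si](C)(C)C(C)(C)C)COCc1ccc(OC)cc1 | intermediate
20 | (3R,4R,5R)-3-[(dimethylamino)methyl]-4-(hydroxymethyl)-5-[(1E,5Z)-7-hydroxy-6-(PMB-oxymethyl)-2-methylhepta-1,5-dien-1-yl]oxolan-2-one | OC[C@H]1[C@H](CN(C)C)C(=O)O[C@@H]1/C=C(\C)CC/C=C(/CO)COCc1ccc(OC)cc1 | intermediate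
21 | (2R,3S,4R)-4-[(dimethylamino)methyl]-2-[(1E,5E)-6-formyl-7-(PMB-oxy)-2-methylhepta-1,5-dien-1-yl]-5-oxooxolane-3-carbaldehyde | O=C[C@H]1[C@H](CN(C)C)C(=O)O[C@@H]1/C=C(\C)CC/C=C(/C=O)COCc1ccc(OC)cc1 | intermediate
22 | dichlorochromium allyl species from 21: CrCl2 on C1, C10=C9 enol ether bearing OSiEt3 (interconverting isomers) | O=C[C@H]1[C@H](CN(C)C)C(=O)O[C@@H]1/C=C(\C)CCC([Cr](Cl)Cl)C(COCc1ccc(OC)cc1)=CO[Si](CC)(CC)CC | intermediate
23 | (8S,9R)-13-(dimethylamino)-8β-hydroxy-14-[(4-methoxybenzyl)oxy]-9β-[(triethylsilyl)oxy]-11,13-dihydromelampolide | O[C@H]1[C@H]2[C@H](CN(C)C)C(=O)O[C@@H]2/C=C(\C)CC/C=C(/COCc3ccc(OC)cc3)[C@H]1O[Si](CC)(CC)CC | intermediate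
24 | N-methyl iodide (13-trimethylammonium salt) of 23 | O[C@H]1[C@H]2[C@H](C[N+](C)(C)C)C(=O)O[C@@H]2/C=C(\C)CC/C=C(/COCc3ccc(OC)cc3)[C@H]1O[Si](CC)(CC)CC.[I-] | intermediate
25 | (8S,9R)-8β-hydroxy-14-[(4-methoxybenzyl)oxy]-9β-[(triethylsilyl)oxy]melampolide | O[C@H]1[C@H]2C(=C)C(=O)O[C@@H]2/C=C(\C)CC/C=C(/COCc3ccc(OC)cc3)[C@H]1O[Si](CC)(CC)CC | intermediate
26 | ethyl 2-(hydroxymethyl)prop-2-enoate | C=C(CO)C(=O)OCC | starting material
27 | ethyl 2-{[(tert-butyldiphenylsilyl)oxy]methyl}prop-2-enoate | C=C(CO[Si](c1ccccc1)(c1ccccc1)C(C)(C)C)C(=O)OCC | intermediate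
28 | 2-{[(tert-butyldiphenylsilyl)oxy]methyl}prop-2-enoic acid | C=C(CO[Si](c1ccccc1)(c1ccccc1)C(C)(C)C)C(=O)O | intermediate
29 | (8S,9R)-8β-[(2-{[(tert-butyldiphenylsilyl)oxy]methyl}prop-2-enoyl)oxy]-14-[(4-methoxybenzyl)oxy]-9β-[(triethylsilyl)oxy]melampolide | C=C(CO[Si](c3ccccc3)(c3ccccc3)C(C)(C)C)C(=O)O[C@H]1[C@H]2C(=C)C(=O)O[C@@H]2/C=C(\C)CC/C=C(/COCc3ccc(OC)cc3)[C@H]1O[Si](CC)(CC)CC | intermediate
30 | (8S,9R)-8β-[(2-{[(tert-butyldiphenylsilyl)oxy]methyl}prop-2-enoyl)oxy]-9β-hydroxy-14-[(4-methoxybenzyl)oxy]melampolide | C=C(CO[Si](c3ccccc3)(c3ccccc3)C(C)(C)C)C(=O)O[C@H]1[C@H]2C(=C)C(=O)O[C@@H]2/C=C(\C)CC/C=C(/COCc3ccc(OC)cc3)[C@H]1O | intermediate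
31 | neryl acetate, (2Z)-3,7-dimethylocta-2,6-dien-1-yl acetate | CC(C)=CCC/C(C)=C\COC(C)=O | starting material
32 | (2Z)-5-(3,3-dimethyloxiran-2-yl)-3-methylpent-2-en-1-yl acetate (racemic at the epoxide) | CC1(C)OC1CC/C(C)=C\COC(C)=O | intermediate
33 | (2Z)-3-methyl-6-oxohex-2-en-1-yl acetate | O=CCC/C(C)=C\COC(C)=O | intermediate
34 | ethyl 2-[bis(2-methylphenoxy)phosphoryl]acetate | CCOC(=O)CP(=O)(Oc1ccccc1C)Oc1ccccc1C | starting material
35 | 3-bromo-1,1-dimethoxypropane | COC(CCBr)OC | starting material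
36 | ethyl 2-[bis(2-methylphenoxy)phosphoryl]-5,5-dimethoxypentanoate | CCOC(=O)C(CCC(OC)OC)P(=O)(Oc1ccccc1C)Oc1ccccc1C | intermediate
37 | ethyl (2Z,6Z)-8-acetoxy-2-(3,3-dimethoxypropyl)-6-methylocta-2,6-dienoate | COC(OC)CC/C(=C/CC/C(C)=C\COC(C)=O)C(=O)OCC | intermediate
38 | (2Z,6Z)-2-(3,3-dimethoxypropyl)-6-methylocta-2,6-diene-1,8-diol | COC(OC)CC/C(=C/CC/C(C)=C\CO)CO | intermediate
39 | (2Z,6Z)-2-(3,3-dimethoxypropyl)-6-methylocta-2,6-diene-1,8-diyl diacetate | COC(OC)CC/C(=C/CC/C(C)=C\COC(C)=O)COC(C)=O | intermediate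
40 | (2Z,6Z)-6-methyl-2-(3-oxopropyl)octa-2,6-diene-1,8-diyl diacetate | O=CCC/C(=C/CC/C(C)=C\COC(C)=O)COC(C)=O | intermediate
41 | but-3-yn-1-ol | C#CCCO | starting material
42 | 4-methyl-3-methylidenepentan-1-ol | CC(C)C(=C)CCO | intermediate
43 | 5-iodo-2-methyl-3-methylidenepentane | CC(C)C(=C)CCI | intermediate
44 | ethyl 2-[bis(2-methylphenoxy)phosphoryl]-6-methyl-5-methylideneheptanoate | CCOC(=O)C(CCC(=C)C(C)C)P(=O)(Oc1ccccc1C)Oc1ccccc1C | intermediate
45 | ethyl (2Z,6Z,10Z)-12-acetoxy-6-(acetoxymethyl)-10-methyl-2-(4-methyl-3-methylidenepentyl)dodeca-2,6,10-trienoate | CCOC(=O)/C(=C\CC/C(=C/CC/C(C)=C\COC(C)=O)COC(C)=O)CCC(=C)C(C)C | intermediate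
46 | (2Z,6Z,10Z)-12-hydroxy-6-(hydroxymethyl)-10-methyl-2-(4-methyl-3-methylidenepentyl)dodeca-2,6,10-trienoic acid | OC(=O)/C(=C\CC/C(=C/CC/C(C)=C\CO)CO)CCC(=C)C(C)C | intermediate
47 | acetic (2Z,6Z,10Z)-12-acetoxy-6-(acetoxymethyl)-10-methyl-2-(4-methyl-3-methylidenepentyl)dodeca-2,6,10-trienoic anhydride | CC(=O)OC(=O)/C(=C\CC/C(=C/CC/C(C)=C\COC(C)=O)COC(C)=O)CCC(=C)C(C)C | intermediate
48 | (2Z,6Z,10Z)-12-acetoxy-6-(acetoxymethyl)-10-methyl-2-(4-methyl-3-methylidenepentyl)dodeca-2,6,10-trienoic acid | OC(=O)/C(=C\CC/C(=C/CC/C(C)=C\COC(C)=O)COC(C)=O)CCC(=C)C(C)C | intermediate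
49 | (8S,9S)-9α-{[(2Z,6Z,10Z)-12-acetoxy-6-(acetoxymethyl)-10-methyl-2-(4-methyl-3-methylidenepentyl)dodeca-2,6,10-trienoyl]oxy}-8β-[(2-{[(tert-butyldiphenylsilyl)oxy]methyl}prop-2-enoyl)oxy]-14-[(4-methoxybenzyl)oxy]melampolide | C=C(CO[Si](c3ccccc3)(c3ccccc3)C(C)(C)C)C(=O)O[C@H]1[C@H]2C(=C)C(=O)O[C@@H]2/C=C(\C)CC/C=C(/COCc3ccc(OC)cc3)[C@@H]1OC(=O)/C(=C\CC/C(=C/CC/C(C)=C\COC(C)=O)COC(C)=O)CCC(=C)C(C)C | intermediate
50 | 14-hydroxy analogue of 49 (PMB removed) | C=C(CO[Si](c3ccccc3)(c3ccccc3)C(C)(C)C)C(=O)O[C@H]1[C@H]2C(=C)C(=O)O[C@@H]2/C=C(\C)CC/C=C(/CO)[C@@H]1OC(=O)/C(=C\CC/C(=C/CC/C(C)=C\COC(C)=O)COC(C)=O)CCC(=C)C(C)C | intermediate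
51 | 14-oxo analogue of 50 (TBDPS ether of the target) | C=C(CO[Si](c3ccccc3)(c3ccccc3)C(C)(C)C)C(=O)O[C@H]1[C@H]2C(=C)C(=O)O[C@@H]2/C=C(\C)CC/C=C(/C=O)[C@@H]1OC(=O)/C(=C\CC/C(=C/CC/C(C)=C\COC(C)=O)COC(C)=O)CCC(=C)C(C)C | intermediate
52 | CNP0240680.3: (6R,7S,8S,9S)-9α-{[(2Z,6Z,10Z)-12-acetoxy-6-(acetoxymethyl)-10-methyl-2-(4-methyl-3-methylidenepentyl)dodeca-2,6,10-trienoyl]oxy}-8β-{[2-(hydroxymethyl)prop-2-enoyl]oxy}-14-oxomelampolide | C=C(CO)C(=O)O[C@H]1[C@H]2C(=C)C(=O)O[C@@H]2/C=C(\C)CC/C=C(/C=O)[C@@H]1OC(=O)/C(=C\CC/C(=C/CC/C(C)=C\COC(C)=O)COC(C)=O)CCC(=C)C(C)C | target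

**Step count and risks**

Total step count: 36. Longest linear sequence: 20 steps (steps 1–6, 8–15, 18, 19, 33–36, from pent-4-yn-1-ol).

Steps most likely to fail:

1. Step 14 (the proposed new method). Intermolecular coupling may outrun ring closure, the allylchromium species may simply be protonated, or the tether may fail to control the transition state, so that the C9 epimer ratio or the C8 face selectivity is poor.

2. Step 33. Activation of the hindered C9–OH may be slow, and SN2′ attack at C1, elimination towards C8, or acyl migration between O8 and O9 may compete with clean inversion.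

3. Step 18. Acylation of the C8–OH, which is flanked by the ring fusion and the cis OSiEt3 group, may be sluggish, with competing silyl migration from O9 to O8 and conjugate addition of DMAP or of the alkoxide to the activated acrylate. Fallback, setting out from 25: the small, more reactive acryloyl chloride (i-Pr2NEt, CH2Cl2, −40 °C) gives (8S,9R)-8β-(prop-2-enoyloxy)-14-[(4-methoxybenzyl)oxy]-9β-[(triethylsilyl)oxy]melampolide F1. Morita–Baylis–Hillman hydroxymethylation (DABCO, aq. formaldehyde, dioxane/H2O, rt; the α-methylene lactone has no α-hydrogen and cannot act as the donor) gives (8S,9R)-8β-{[2-(hydroxymethyl)prop-2-enoyl]oxy}-14-[(4-methoxybenzyl)oxy]-9β-[(triethylsilyl)oxy]melampolide F2. Silylation (TBDPSCl, imidazole, CH2Cl2) comes back to the route at 29.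

**Further compounds**

F1 | step 18 | (8S,9R)-8β-(prop-2-enoyloxy)-14-[(4-methoxybenzyl)oxy]-9β-[(triethylsilyl)oxy]melampolide | C=CC(=O)O[C@H]1[C@H]2C(=C)C(=O)O[C@@H]2/C=C(\C)CC/C=C(/COCc3ccc(OC)cc3)[C@H]1O[Si](CC)(CC)CC
F2 | step 18 | (8S,9R)-8β-{[2-(hydroxymethyl)prop-2-enoyl]oxy}-14-[(4-methoxybenzyl)oxy]-9β-[(triethylsilyl)oxy]melampolide | C=C(CO)C(=O)O[C@H]1[C@H]2C(=C)C(=O)O[C@@H]2/C=C(\C)CC/C=C(/COCc3ccc(OC)cc3)[C@H]1O[Si](CC)(CC)CC
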